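**Plan**

1. Numbering of the bicyclo[3.3.1]non-2-ene core, used for all intermediates: C1 bridgehead (CHO), C2 (=C3, CHO), C4, C5 bridgehead (CH3), C6, C7, C8 (6-methylhept-5-en-2-yl), C9 (OAc). Ring A is C1-C2-C3-C4-C5-C9; ring B is C1-C9-C5-C6-C7-C8.
2. Retrosynthesis: C9-OAc, C2-CHO and C1-CHO go back to a C9 ketone, a C2 ketone (enol triflate, then carbonylation) and a C1 dimethyl acetal. Ring A is cut at C4-C5 (bridging Michael addition of the C5 enolate to a C2 acryloyl group), the acetal carbon is cut from C1, and ring B is cut at C6-C7 and C1-C8.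
3. Enabling feature: in ring B, C9 is at the carbonyl level; C1 lies between C9 and the C2 carbonyl (the central carbon of a 1,3-diketone); C5(CH3)-C6H2 maps onto a methacryloyl unit; C7-C8 maps onto the C=C of a nitroalkene that already carries the side chain. Ring B is therefore the retron of a double Michael annulation closed by attack of the C7 nitronate on C6, with nitro as a traceless activator.
4. Forward order: (R)-citronellyl bromide to the nitroalkene; double Michael annulation with an enedione (C1-C8, then ring closure C6-C7) gives ring B; denitration; C1 formyl equivalent; ring A by elimination and Michael addition (C4-C5); C2 triflate, C9 reduction, acetylation, C2 formylation, acetal hydrolysis.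
5. Stereochemistry: the side-chain centre comes from the chiral pool; C8 from catalyst control in the first Michael addition; C1 from alkylation anti to the C8 substituent; C5 from the geometric demand of bridging; C9 from hydride attack over ring A.

Key step: step 4

Assumption: the (1R,2R)-amino-thiourea is taken to direct the carbon acid to the nitroalkene face that gives 8S, by analogy with its known sense of induction for β-substituted nitroalkenes; if a trial shows the opposite sense, its (1S,2S) enantiomer is used with no other change.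

**Route**

Step 1
Reactants: 1 (6R)-8-bromo-2,6-dimethyloct-2-ene [(R)-citronellyl bromide]
Product: 2 (6R)-2,6-dimethyl-8-nitrooct-2-ene
Conditions: NaNO2, DMF, rt
Reagents that add atoms: sodium nitrite, [Na+].[O-]N=O
Why: Kornblum nitrite displacement (SN2) at the primary bromide should give the primary nitroalkane, and the remote stereocentre is not involved.

Step 2
Reactants: 2 (6R)-2,6-dimethyl-8-nitrooct-2-ene
Product: 5 (1E,3R)-3,7-dimethyl-1-nitroocta-1,6-diene, via alpha-phenylselanyl nitroalkane 3 (not isolated), via selenoxide 4 (not isolated)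
Conditions: n-BuLi, THF, -78 °C; PhSeBr; then 30% H2O2, pyridine, 0 °C
Reagents that add atoms: none
Why: C-selenenylation of the lithium nitronate followed by selenoxide syn-elimination (the only β-hydrogens are on C2 of the chain) should give the conjugated nitroalkene as the more stable E isomer, and the allylic stereocentre should survive because the product meets no base stronger than pyridine.

Step 3
Reactants: 6 3-methylbut-3-en-2-one; 7 3-methoxypropanoyl chloride
Product: 8 1-methoxy-6-methylhept-6-ene-3,5-dione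
Conditions: MgBr2·OEt2, iPr2NEt, CH2Cl2, 0 °C to rt; dilute HCl work-up
Reagents that add atoms: none
Why: soft enolisation of the methyl ketone as its magnesium enolate and C-acylation by the acid chloride (crossed Claisen-type acylation) should give the 1,3-diketone, which is protected from further acylation as its magnesium diketonate; no stereocentre is formed.

Step 4
Reactants: 5 (1E,3R)-3,7-dimethyl-1-nitroocta-1,6-diene; 8 1-methoxy-6-methylhept-6-ene-3,5-dione
Product: 10 (3S)-2-(3-methoxypropanoyl)-6-methyl-3-[(2R)-6-methylhept-5-en-2-yl]-4-nitrocyclohexan-1-one, via open-chain Michael adduct 9 (not isolated)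
Conditions: 1-[3,5-bis(trifluoromethyl)phenyl]-3-[(1R,2R)-2-(dimethylamino)cyclohexyl]thiourea (10 mol %), toluene, rt; then KOH (0.3 equiv), EtOH, 0 °C
Reagents that add atoms: none
Why: The amine of the catalyst deprotonates the enolised diketone 8 at C1 while the thiourea binds the nitro group of 5, so C1 adds to C8 and gives 9; hydroxide then regenerates the nitronate, whose carbon C7 adds to C6, the unsubstituted β-carbon of the C9(=O)-C5(CH3)=C6H2 enone, and closes ring B (double Michael annulation, formal [4+2]). The closest known reaction type is the bifunctional-thiourea-catalysed Michael addition of a γ,δ-unsaturated β-dicarbonyl compound to a nitroalkene followed by base-induced intramolecular nitro-Michael closure to a 4-nitrocyclohexanone. Ring B closes in the 6-endo-trig mode, the only productive mode for a nitronate tethered to the carbonyl end of a vinyl ketone, since 5-exo attack would have to hit the α-carbon C5. C8 is the only centre that must be controlled here and is set by the catalyst in the first addition; C7 (nitro), C5 (enolisable) and C1 (enolised diketone) form as mixtures or under thermodynamic control and are cleared or reset in steps 5 to 7. The step needs C- over O-alkylation of the diketone, closure on a single acceptor, and no γ-deprotonation of 5; the hydrogen-bonded soft enol, the presence of only one enone, and the weak amine base in the first stage should secure these.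

Step 5
Reactants: 10 (3S)-2-(3-methoxypropanoyl)-6-methyl-3-[(2R)-6-methylhept-5-en-2-yl]-4-nitrocyclohexan-1-one
Product: 11 (3S)-2-(3-methoxypropanoyl)-6-methyl-3-[(2R)-6-methylhept-5-en-2-yl]cyclohexan-1-one
Conditions: Bu3SnH (5 equiv, 0.2 M), AIBN, toluene, 110 °C
Reagents that add atoms: none
Why: radical denitration (stannyl radical adds to a nitro oxygen, β-scission gives the secondary C7 radical, hydrogen transfer from the stannane) should replace NO2 by H; at this hydride concentration hydrogen transfer should outrun 6-exo cyclisation onto the side-chain alkene, and C7 ceases to be a stereocentre.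

Step 6
Reactants: 11 (3S)-2-(3-methoxypropanoyl)-6-methyl-3-[(2R)-6-methylhept-5-en-2-yl]cyclohexan-1-one
Product: 12 (2R,3S)-2-(dimethoxymethyl)-2-(3-methoxypropanoyl)-6-methyl-3-[(2R)-6-methylhept-5-en-2-yl]cyclohexan-1-one
Conditions: HC(OMe)3, BF3·OEt2, CH2Cl2, -30 °C; then 11, iPr2NEt, -78 °C to 0 °C
Reagents that add atoms: trimethyl orthoformate, COC(OC)OC
Why: C-alkylation of the enolised 1,3-diketone at C1 by the dimethoxycarbenium ion (acetal variant of enol formylation) should create the quaternary centre; the electrophile should enter anti to the C8 side chain, which lies pseudo-axial beside the fully substituted enol carbon, so the acetal carbon ends trans and the acyl group cis to the side chain.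

Step 7
Reactants: 12 (2R,3S)-2-(dimethoxymethyl)-2-(3-methoxypropanoyl)-6-methyl-3-[(2R)-6-methylhept-5-en-2-yl]cyclohexan-1-one
Product: 14 (1R,5R,8S)-1-(dimethoxymethyl)-5-methyl-8-[(2R)-6-methylhept-5-en-2-yl]bicyclo[3.3.1]nonane-2,9-dione, via vinyl ketone 13 (not isolated)
Conditions: KN(SiMe3)2 (2.2 equiv), THF, -78 °C to 0 °C; aq. NH4Cl
Reagents that add atoms: none
Why: E1cB loss of methoxide from the C3 enolate unmasks the vinyl ketone, and the C5 enolate (the only enolisable position of the C9 ketone) adds to C4 in an intramolecular Michael addition (6-endo-trig) that closes ring A; a three-carbon bridge can span C1 and C5 only on the face of ring B that carries the axial acyl group, which fixes C5 as R.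

Step 8
Reactants: 14 (1R,5R,8S)-1-(dimethoxymethyl)-5-methyl-8-[(2R)-6-methylhept-5-en-2-yl]bicyclo[3.3.1]nonane-2,9-dione
Product: 15 (1S,5R,8S)-1-(dimethoxymethyl)-5-methyl-8-[(2R)-6-methylhept-5-en-2-yl]-9-oxobicyclo[3.3.1]non-2-en-2-yl trifluoromethanesulfonate
Conditions: KN(SiMe3)2, THF, -78 °C; PhNTf2, -78 °C to 0 °C; aq. NH4Cl
Reagents that add atoms: N-phenylbis(trifluoromethanesulfonimide), O=S(=O)(N(c1ccccc1)S(=O)(=O)C(F)(F)F)C(F)(F)F
Why: enolate O-sulfonylation should be regiospecific because only the C2 ketone has α-hydrogens (at C3), the C9 ketone being held between two quaternary bridgeheads.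

Step 9
Reactants: 15 (1S,5R,8S)-1-(dimethoxymethyl)-5-methyl-8-[(2R)-6-methylhept-5-en-2-yl]-9-oxobicyclo[3.3.1]non-2-en-2-yl trifluoromethanesulfonate
Product: 16 (1S,5R,8S,9R)-1-(dimethoxymethyl)-9-hydroxy-5-methyl-8-[(2R)-6-methylhept-5-en-2-yl]bicyclo[3.3.1]non-2-en-2-yl trifluoromethanesulfonate
Conditions: NaBH4, MeOH, 0 °C
Reagents that add atoms: none
Why: borohydride reduction of the C9 ketone should occur with hydride approaching over ring A (flattened by C2=C3, one syn-axial hydrogen at C4) and not over ring B (syn-axial hydrogens at C6 and C8), which places the hydroxyl over ring B (9R); enol triflate and acetal are inert.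

Step 10
Reactants: 16 (1S,5R,8S,9R)-1-(dimethoxymethyl)-9-hydroxy-5-methyl-8-[(2R)-6-methylhept-5-en-2-yl]bicyclo[3.3.1]non-2-en-2-yl trifluoromethanesulfonate
Product: 17 (1S,5R,8S,9R)-9-acetoxy-1-(dimethoxymethyl)-5-methyl-8-[(2R)-6-methylhept-5-en-2-yl]bicyclo[3.3.1]non-2-en-2-yl trifluoromethanesulfonate
Conditions: Ac2O, DMAP, pyridine, CH2Cl2, rt
Reagents that add atoms: acetic anhydride, CC(=O)OC(C)=O
Why: DMAP-catalysed O-acylation of the hindered secondary alcohol should proceed with retention at C9.

Step 11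
Reactants: 17 (1S,5R,8S,9R)-9-acetoxy-1-(dimethoxymethyl)-5-methyl-8-[(2R)-6-methylhept-5-en-2-yl]bicyclo[3.3.1]non-2-en-2-yl trifluoromethanesulfonate
Product: 18 (1R,5R,8S,9R)-1-(dimethoxymethyl)-2-formyl-5-methyl-8-[(2R)-6-methylhept-5-en-2-yl]bicyclo[3.3.1]non-2-en-9-yl acetate
Conditions: Pd(OAc)2 (5 mol %), 1,3-bis(diphenylphosphino)propane, CO (1 atm), Et3SiH, Et3N, DMF, 70 °C
Reagents that add atoms: carbon monoxide, [C-]#[O+]
Why: palladium-catalysed reductive carbonylation (formylation) of the enol triflate, by oxidative addition to zerovalent palladium, CO insertion and hydride transfer from the silane to the acylpalladium, should give the enal without touching acetate, acetal or the trisubstituted alkene.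

Step 12
Reactants: 18 (1R,5R,8S,9R)-1-(dimethoxymethyl)-2-formyl-5-methyl-8-[(2R)-6-methylhept-5-en-2-yl]bicyclo[3.3.1]non-2-en-9-yl acetate
Product: 19 (1R,5R,8S,9R)-1,2-diformyl-5-methyl-8-[(2R)-6-methylhept-5-en-2-yl]bicyclo[3.3.1]non-2-en-9-yl acetate
Conditions: TsOH·H2O (cat.), acetone-H2O (10:1), rt
Reagents that add atoms: water, O
Why: acid-catalysed acetal hydrolysis should release the C1 aldehyde; C1 is quaternary, so nothing can epimerise, and acetate, enal and the trisubstituted alkene should tolerate dilute acid at rt.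

**Compound list**

1 | (6R)-8-bromo-2,6-dimethyloct-2-ene | C[C@H](CCC=C(C)C)CCBr | starting material
2 | (6R)-2,6-dimethyl-8-nitrooct-2-ene | C[C@H](CCC=C(C)C)CC[N+](=O)[O-] | intermediate
3 | (3R)-3,7-dimethyl-1-nitro-1-(phenylselanyl)oct-6-ene, C1 epimers, not isolated | C[C@H](CCC=C(C)C)CC([Se]c1ccccc1)[N+](=O)[O-] | intermediate
4 | (3R)-3,7-dimethyl-1-nitro-1-(phenylseleninyl)oct-6-ene, not isolated | C[C@H](CCC=C(C)C)CC([Se](=O)c1ccccc1)[N+](=O)[O-] | intermediate
5 | (1E,3R)-3,7-dimethyl-1-nitroocta-1,6-diene | C[C@H](CCC=C(C)C)/C=C/[N+](=O)[O-] | intermediate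
6 | 3-methylbut-3-en-2-one | CC(=O)C(C)=C | starting material
7 | 3-methoxypropanoyl chloride | COCCC(=O)Cl | starting material
8 | 1-methoxy-6-methylhept-6-ene-3,5-dione | COCCC(=O)CC(=O)C(C)=C | intermediate
9 | 4-[(2S,3R)-3,7-dimethyl-1-nitrooct-6-en-2-yl]-1-methoxy-6-methylhept-6-ene-3,5-dione, not isolated | C=C(C)C(=O)C(C(=O)CCOC)[C@@H](C[N+](=O)[O-])[C@H](C)CCC=C(C)C | intermediate
10 | (3S)-2-(3-methoxypropanoyl)-6-methyl-3-[(2R)-6-methylhept-5-en-2-yl]-4-nitrocyclohexan-1-one, C2/C4/C6 as formed | COCCC(=O)C1C(=O)C(C)CC([N+](=O)[O-])[C@H]1[C@H](C)CCC=C(C)C | intermediate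
11 | (3S)-2-(3-methoxypropanoyl)-6-methyl-3-[(2R)-6-methylhept-5-en-2-yl]cyclohexan-1-one, C2 enolised, C6 epimers | COCCC(=O)C1C(=O)C(C)CC[C@H]1[C@H](C)CCC=C(C)C | intermediate
12 | (2R,3S)-2-(dimethoxymethyl)-2-(3-methoxypropanoyl)-6-methyl-3-[(2R)-6-methylhept-5-en-2-yl]cyclohexan-1-one, C6 epimers | COCCC(=O)[C@@]1(C(OC)OC)C(=O)C(C)CC[C@H]1[C@H](C)CCC=C(C)C | intermediate
13 | (2R,3S)-2-(dimethoxymethyl)-6-methyl-3-[(2R)-6-methylhept-5-en-2-yl]-2-(prop-2-enoyl)cyclohexan-1-one, not isolated | C=CC(=O)[C@@]1(C(OC)OC)C(=O)C(C)CC[C@H]1[C@H](C)CCC=C(C)C | intermediate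
14 | (1R,5R,8S)-1-(dimethoxymethyl)-5-methyl-8-[(2R)-6-methylhept-5-en-2-yl]bicyclo[3.3.1]nonane-2,9-dione | O=C1[C@@]2(C)CCC(=O)[C@]1(C(OC)OC)[C@H]([C@H](C)CCC=C(C)C)CC2 | intermediate
15 | (1S,5R,8S)-1-(dimethoxymethyl)-5-methyl-8-[(2R)-6-methylhept-5-en-2-yl]-9-oxobicyclo[3.3.1]non-2-en-2-yl trifluoromethanesulfonate | O=C1[C@@]2(C)CC=C(OS(=O)(=O)C(F)(F)F)[C@]1(C(OC)OC)[C@H]([C@H](C)CCC=C(C)C)CC2 | intermediate
16 | (1S,5R,8S,9R)-1-(dimethoxymethyl)-9-hydroxy-5-methyl-8-[(2R)-6-methylhept-5-en-2-yl]bicyclo[3.3.1]non-2-en-2-yl trifluoromethanesulfonate | O[C@@H]1[C@@]2(C)CC=C(OS(=O)(=O)C(F)(F)F)[C@]1(C(OC)OC)[C@H]([C@H](C)CCC=C(C)C)CC2 | intermediate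
17 | (1S,5R,8S,9R)-9-acetoxy-1-(dimethoxymethyl)-5-methyl-8-[(2R)-6-methylhept-5-en-2-yl]bicyclo[3.3.1]non-2-en-2-yl trifluoromethanesulfonate | CC(=O)O[C@@H]1[C@@]2(C)CC=C(OS(=O)(=O)C(F)(F)F)[C@]1(C(OC)OC)[C@H]([C@H](C)CCC=C(C)C)CC2 | intermediate
18 | (1R,5R,8S,9R)-1-(dimethoxymethyl)-2-formyl-5-methyl-8-[(2R)-6-methylhept-5-en-2-yl]bicyclo[3.3.1]non-2-en-9-yl acetate | CC(=O)O[C@@H]1[C@@]2(C)CC=C(C=O)[C@]1(C(OC)OC)[C@H]([C@H](C)CCC=C(C)C)CC2 | intermediate
19 | (1R,5R,8S,9R)-1,2-diformyl-5-methyl-8-[(2R)-6-methylhept-5-en-2-yl]bicyclo[3.3.1]non-2-en-9-yl acetate | CC(=O)O[C@@H]1[C@@]2(C)CC=C(C=O)[C@]1(C=O)[C@H]([C@H](C)CCC=C(C)C)CC2 | target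

**Step count and risks**

Total step count: 12. Longest linear sequence: 11 steps (steps 1, 2 and 4 to 12 from compound 1; step 3 prepares the second fragment).

The three steps most likely to fail:

Step 4 (key step). Retro-Michael cleavage of the open-chain adduct and oligomerisation of the enedione may compete with the slow closure onto the α-methylated enone, and facial control at C8 may erode if catalyst and resident stereocentre are mismatched. The fallback sets out from 5 and 8 and returns at 10; it replaces the stepwise anionic annulation by a concerted [4+2] reaction. Diketone 8 is O-silylated (Me3SiCl, Et3N, MeCN) to the 2-silyloxy diene (4Z)-1-methoxy-6-methyl-5-[(trimethylsilyl)oxy]hepta-4,6-dien-3-one F1. A thermal Diels-Alder reaction of F1 with nitroalkene 5 (toluene, 90 °C), in the usual orientation with nitro para to silyloxy, should form C1-C8 and C6-C7 together and give the silyl enol ether 1-[(6S)-3-methyl-6-[(2R)-6-methylhept-5-en-2-yl]-5-nitro-2-[(trimethylsilyl)oxy]cyclohex-2-en-1-yl]-3-methoxypropan-1-one F2. Mild hydrolysis (K2CO3, MeOH) returns 10; C8 epimers are separated at that stage if the acyclic stereocentre alone gives too little facial bias.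

Step 7. Methoxide released by the elimination may attack the non-enolisable 1,3-diketone (retro-Claisen cleavage) or add to the acryloyl group before the bridging Michael addition takes place. The fallback sets out from 12 and returns at 14; it separates the two events and closes the ring from a silyl enol ether. An amine base that buffers the leaving group as methanol (DBU, MeCN, 50 °C) gives enone 13, which is isolated. The C9 ketone, which has an α-hydrogen only at C5, is converted (Me3SiOTf, Et3N, CH2Cl2, -78 °C) into the silyl enol ether 1-[(1R,6S)-1-(dimethoxymethyl)-3-methyl-6-[(2R)-6-methylhept-5-en-2-yl]-2-[(trimethylsilyl)oxy]cyclohex-2-en-1-yl]prop-2-en-1-one F3. Ring A is then closed by a fluoride-triggered Mukaiyama-Michael-type addition ([Bu4N][Ph3SiF2], THF, -78 °C to 0 °C), which frees the C5 enolate with no alkoxide present, to give 14.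

Step 11. Hydride transfer to the vinylpalladium intermediate before CO insertion (hydrogenolysis of the triflate) may dominate at this hindered position. The fallback sets out from 15 and returns at 18; it uses alkoxycarbonylation and a redox adjustment instead of reductive carbonylation. Pd(OAc)2, 1,3-bis(diphenylphosphino)propane, CO, MeOH and Et3N in DMF give the keto ester methyl (1S,5R,8S)-1-(dimethoxymethyl)-5-methyl-8-[(2R)-6-methylhept-5-en-2-yl]-9-oxobicyclo[3.3.1]non-2-ene-2-carboxylate F4. iBu2AlH (CH2Cl2, -78 °C to 0 °C) should reduce the ester and the C9 ketone, with the same facial course as in step 9, to the diol (1R,5R,8S,9R)-1-(dimethoxymethyl)-2-(hydroxymethyl)-5-methyl-8-[(2R)-6-methylhept-5-en-2-yl]bicyclo[3.3.1]non-2-en-9-ol F5. MnO2 (CH2Cl2) oxidises only the allylic alcohol to the hydroxy enal (1R,5R,8S,9R)-1-(dimethoxymethyl)-9-hydroxy-5-methyl-8-[(2R)-6-methylhept-5-en-2-yl]bicyclo[3.3.1]non-2-ene-2-carbaldehyde F6, and acetylation (Ac2O, DMAP, pyridine) gives 18.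

**Further compounds**

F1 | step 4 | (4Z)-1-methoxy-6-methyl-5-[(trimethylsilyl)oxy]hepta-4,6-dien-3-one | COCCC(=O)/C=C(O[Si](C)(C)C)/C(C)=C
F2 | step 4 | 1-[(6S)-3-methyl-6-[(2R)-6-methylhept-5-en-2-yl]-5-nitro-2-[(trimethylsilyl)oxy]cyclohex-2-en-1-yl]-3-methoxypropan-1-one | COCCC(=O)C1C(O[Si](C)(C)C)=C(C)CC([N+](=O)[O-])[C@H]1[C@H](C)CCC=C(C)C
F3 | step 7 | 1-[(1R,6S)-1-(dimethoxymethyl)-3-methyl-6-[(2R)-6-methylhept-5-en-2-yl]-2-[(trimethylsilyl)oxy]cyclohex-2-en-1-yl]prop-2-en-1-one | C=CC(=O)[C@@]1(C(OC)OC)C(O[Si](C)(C)C)=C(C)CC[C@H]1[C@H](C)CCC=C(C)C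
F4 | step 11 | methyl (1S,5R,8S)-1-(dimethoxymethyl)-5-methyl-8-[(2R)-6-methylhept-5-en-2-yl]-9-oxobicyclo[3.3.1]non-2-ene-2-carboxylate | O=C1[C@@]2(C)CC=C(C(=O)OC)[C@]1(C(OC)OC)[C@H]([C@H](C)CCC=C(C)C)CC2
F5 | step 11 | (1R,5R,8S,9R)-1-(dimethoxymethyl)-2-(hydroxymethyl)-5-methyl-8-[(2R)-6-methylhept-5-en-2-yl]bicyclo[3.3.1]non-2-en-9-ol | O[C@@H]1[C@@]2(C)CC=C(CO)[C@]1(C(OC)OC)[C@H]([C@H](C)CCC=C(C)C)CC2
F6 | step 11 | (1R,5R,8S,9R)-1-(dimethoxymethyl)-9-hydroxy-5-methyl-8-[(2R)-6-methylhept-5-en-2-yl]bicyclo[3.3.1]non-2-ene-2-carbaldehyde | O[C@@H]1[C@@]2(C)CC=C(C=O)[C@]1(C(OC)OC)[C@H]([C@H](C)CCC=C(C)C)CC2
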